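What did the winter flask hold at 30 h, with its substrate at 1.8 M?

| flask | substrate | gas phase | free catalyst | remark | time |
|---|---|---|---|---|---|
| winter | 1.8 M | 200 mM (held) | 3.6 mM | the very flask that is asked about, followed so far |  |
| dawn | 0.90 M | 200 mM (held) | 3.6 mM | run made earlier |  |
| flask | 1.8 M | 200 mM (held) | 3.6 mM |  | 30 h |

- winter (time / h: target / %): 0.833: 4.7; 2.50: 12.4; 4.00: 20.4; 6.00: 28.8; 10.0: 43.6; 12.0: 49.5
- dawn (time / h: target / %): 5.00: 24.9; 10.0: 44.4; 15.0: 58.1; 20.0: 66.5; 25.0: 74.2; 30.0: 80.2

(each reading ± 0.5 percentage points)

- the target standing at 30 h, as a percentage of the substrate charged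
- concentration of dissolved gas in solution at 3.0 h, in percent of saturation
- the change that raises the amount of target at 30 h, in percent of the substrate charged most ("none" if none brings more than 2 percentage points) (Sunday's / Thursday's / Tuesday's / none)
- amount of target at 30 h, in percent of the substrate charged, after Tuesday's

- Sunday's: doubling the saturation concentration of gas phase, all else as stated
- Thursday's: doubling the transfer coefficient of the gas phase, all else as stated
- Tuesday's: doubling the amount of free catalyst, all else as stated

- at the start none of the gas is dissolved
- steps thought possible: dissolved gas -> decomposed reagent; substrate + dissolved gas -> uncatalysed product; gas phase <-> dissolved gas; dissolved gas + free catalyst -> spent catalyst; substrate + dissolved gas + free catalyst -> free catalyst + target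

I worked with the fraction of substrate left, not the fraction made, and took the target as the substrate gone. Its negative logarithm I called the exposure: a pseudo-first-order constant summed over time. I imagined two extreme flasks. In the first, transfer capped the molar rate of the gas-consuming reaction, so dawn's percentages should have stood 2.00 times winter's. At 10.0 h the ratio read 1.02, less than that, so the two runs lay far from this extreme. In the second, gas and catalyst held steady and exposure grew in a straight line. Dawn's exposure at 10.0 h then projected to 1.76 at 30.0 h. The reading gave 1.62, lower than the line, so the dawn run lay just below this extreme.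

I carried dawn's bend over to winter, scaling by the two exposures at 10.0 h. The exposure of the winter flask at 30 h, the negative logarithm of its fraction of substrate left, came to 1.58. That meant 79.4 % target. If the gas and the loss per catalyst stayed unchanged, exposure scaled with the catalyst charged, so I put Tuesday's at 95.8 %.

The forecast said 80 % where I had 79.4 %, 95 % where I had 95.8 %, and further 92 % and Tuesday's, and held that “Gas transfer is therefore not limiting”.

The flask gave 79.1 %, 92.5 %, Tuesday's with a gain of 16 percentage points against 14 points for Sunday's, and 95.4 %.

    dissolved gas → decomposed reagent (k = 0.0350 h⁻¹)
    substrate + dissolved gas → uncatalysed product (k = 0.00210 L mol⁻¹ h⁻¹)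
    gas phase ⇌ dissolved gas, rate k3*(csat - [dissolved gas]) (kL = 6.50 h⁻¹)
    dissolved gas + free catalyst → spent catalyst (k = 0.0610 L mol⁻¹ h⁻¹)
    substrate + dissolved gas + free catalyst → free catalyst + target (k = 91.0 L² mol⁻² h⁻¹)

With free catalyst at 3.10 mM or 4.24 mM, the other amounts and the time held, the target in the winter flask moved by 5 points, so the forecast's 80 % belonged to this charge and not to those. A neighbouring flask held 0.0014 M of free catalyst. Scaling gave it an exposure of 0.614, hence 45.9 % target. At 30.0 h it kept 70.2 % of its free catalyst, against 70.6 % in the winter flask, and stood at 46.1 % target.

(The readings come from a simulation for substances that don't exist.)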